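The flask holds 0.80 M of starting material, 0.800 M of second substrate and 3.4 mM of free catalyst, and I must decide whether to charge more free catalyst. For that I want the time to convert 20 % of the starting material.

| flask | starting material | second substrate | free catalyst | remark |
|---|---|---|---|---|
| beta | 0.40 M | 0.80 M | 3.4 mM | run made earlier |
| alpha | 1.6 M | 0.80 M | 3.4 mM | run made earlier |
| flask | 0.80 M | 0.800 M | 3.4 mM |  |

| run | time / h | target / % | starting material / % |
|---|---|---|---|
| beta | 1.50 | 5.4 | 93.3 |
| beta | 3.00 | 11.8 | 88.1 |
| beta | 5.00 | 19.5 | 80.8 |
| beta | 6.00 | 22.5 | 76.4 |
| alpha | 0.500 | 1.3 | 98.4 |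
| alpha | 1.33 | 2.6 | 97.3 |
| alpha | 3.00 | 5.2 | 94.2 |
| alpha | 6.00 | 11.3 | 88.8 |

(readings scatter by 0.3 percentage points)

1. factor on the rate of making target when 20 % of the starting material are converted if free catalyst is charged twice over
2. factor on the rate when 20 % of the starting material are converted if free catalyst is charged at 15 mM instead

At 6.00 h the beta run had made 22.5 % target from 0.40 M and the alpha run 11.3 % from 1.6 M. So 4.00 times the charge made about twice the amount in moles, and the rate bends towards a ceiling. I therefore write the rate as V·c/(K + c), with c for c(starting material) and the second substrate, charged alike in all three flasks, folded into K. Integrated, this gives V·t = K·ln(charge/c) + (charge − c), one line per run. Taking the target made as the starting material converted, the two lines give the readings K = 0.673 M and V = 0.0436 M h⁻¹.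

For this flask the same line gives 7.12 h, the time to convert 20 % of the starting material. No earlier run varies the catalyst, so I guess that rate scales with charge. Doubling then gives a factor of 2 and 3.56 h, while 15 mM gives 4.41 and 1.61 h.

The forecast puts the factors slightly above mine, at 2.05 and 4.6, and warns: “Catalyst order itself remains untested”.

This flask converts 20 % of the starting material at 7.08 h, against my 7.12 h, and the factors come out at 2.00 on doubling and 4.42 at 15 mM, where my scaling gives 4.41.

    starting material + free catalyst ⇌ catalyst intermediate A (K = 8.80 L mol⁻¹, k = 46.0 L mol⁻¹ h⁻¹)
    catalyst intermediate A → free catalyst + target (k = 12.0 h⁻¹)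
    second substrate + free catalyst ⇌ catalyst intermediate B (K = 0.800 L mol⁻¹, k = 280 L mol⁻¹ h⁻¹)
    catalyst intermediate B → free catalyst + second product (k = 22.0 h⁻¹)
    free catalyst → spent catalyst (k = 4.80 × 10⁻⁴ h⁻¹)

While it is free, free catalyst has a half-life of 1440 h against loss, far longer than the 7.08 h this flask takes to convert 20 % of the starting material. In this flask at 8.00 h spent catalyst stands at 0.112 % of the catalyst charged.

The readings stem from a simulated flask for an exercise; the scatter is artificial.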